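**Retrosynthetic overview** (ring A carries the propenol chain, ring B is the middle benzo ring, ring C is the catechol; dioxane 1 is fused to ring B, dioxane 2 to ring A)
1. Target 17 ⇐ enoate reduction, Wittig olefination and debenzylation ⇐ bis-dioxane aldehyde 14.
2. Dioxane 2 ⇐ benzylic C3–O bond (syn epoxide opening by the 3-OH of 6) plus C2–O–aryl bond (SNAr at the C–F para to CHO) ⇐ epoxy alcohol 12 + 6.
3. 12 ⇐ organocatalytic epoxidation of enal 10 ⇐ two-carbon homologation of aldehyde 8.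
4. Dioxane 1 ⇐ the same annulation of epoxy alcohol 5 with 6; 5 ⇐ organocatalytic epoxidation (enantiomeric catalyst) of enal 3 ⇐ aldehyde 1.
5. Ring order: dioxane 1 first, then dioxane 2; the formyl group of 6 is both the SNAr activator and the handle for the next chain extension.

Assumption: the target is taken exactly as drawn, (2R,3R) in dioxane 2 and (2S,3S) in dioxane 1, both trans (benzodioxine locants: C2 bears CH2OH, C3 bears the aryl group); 1, 6, the Wittig reagents and both enantiomers of the prolinol silyl ether catalyst are bought.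

**Step 1**
Reactants: 1 3,4-bis(benzyloxy)benzaldehyde
Product: 3 (E)-3-[3,4-bis(benzyloxy)phenyl]prop-2-enal, via vinyl dioxolane 2 (not isolated)
Conditions: (1,3-dioxolan-2-ylmethyl)triphenylphosphonium bromide, KOtBu, THF, 0 °C to rt; then 1 M HCl, THF, rt
Reagents that add atoms: (1,3-dioxolan-2-ylmethyl)triphenylphosphonium bromide, [Br-].C1COC(C[P+](c2ccccc2)(c2ccccc2)c2ccccc2)O1; water, O
Why: Wittig reaction with a masked formylmethyl ylide followed by acetal hydrolysis gives the homologated enal, and the acid step isomerises any Z isomer to the conjugated E-enal.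

**Step 2**
Reactants: 3 (E)-3-[3,4-bis(benzyloxy)phenyl]prop-2-enal
Product: 5 [(2S,3S)-3-[3,4-bis(benzyloxy)phenyl]oxiran-2-yl]methanol, via epoxy aldehyde 4 (not isolated)
Conditions: (R)-2-{bis[3,5-bis(trifluoromethyl)phenyl](trimethylsilyloxy)methyl}pyrrolidine (10 mol%), 35% aq. H2O2, CH2Cl2, rt; then NaBH4, MeOH, 0 °C; crude product used directly
Reagents that add atoms: hydrogen peroxide, OO
Why: Jørgensen-type iminium/enamine organocatalytic epoxidation, in which the (R)-catalyst shields the Si face of C-β of the E-iminium so that HOO− adds to the Re face and the enamine closes on the O–O bond to the trans (2R,3S)-epoxy aldehyde (this sense follows from the usual shielding model and should be confirmed on the first batch); NaBH4 then reduces the aldehyde without touching either stereocenter (the C2 descriptor changes only through CIP priorities).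

**Step 3**
Reactants: 5 [(2S,3S)-3-[3,4-bis(benzyloxy)phenyl]oxiran-2-yl]methanol; 6 4-fluoro-3-hydroxybenzaldehyde
Product: 8 (2S,3S)-3-[3,4-bis(benzyloxy)phenyl]-2-(hydroxymethyl)-2,3-dihydro-1,4-benzodioxine-6-carbaldehyde, via threo diol ether 7 (not isolated)
Conditions: 6 (1.3 equiv), toluene/CH2Cl2, 40 °C, no base; then Cs2CO3, DMF, 70 °C
Reagents that add atoms: none
Why: Proposed new method: base-free syn (retentive) phenolysis/SNAr annulation, in which the acidic phenol 6 hydrogen-bonds to the epoxide oxygen of the p-benzyloxy-activated aryl epoxide in a non-polar medium, benzylic C–O ionisation gives a contact ion pair whose aryloxide stays hydrogen-bonded to the nascent C2 hydroxyl and collapses at the benzylic carbon on the face the oxygen has just left (retention, threo ether 7), and Cs2CO3 then closes the ring by intramolecular SNAr of the secondary alkoxide on the C–F bond para to the formyl group (six-membered closure, retention at C2), so the trans (2S,3S) dioxane forms with the oxygen para to CHO on the CH2OH-bearing carbon by construction; the closest known reactions are the syn opening of trans-3-(4-methoxyphenyl)glycidic esters by acidic thiophenols and the base-mediated tandem epoxide opening/aryl ether ring closure of ortho-halophenols, which proceeds with inversion.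

**Step 4**
Reactants: 8 (2S,3S)-3-[3,4-bis(benzyloxy)phenyl]-2-(hydroxymethyl)-2,3-dihydro-1,4-benzodioxine-6-carbaldehyde
Product: 10 (E)-3-[(2S,3S)-3-[3,4-bis(benzyloxy)phenyl]-2-(hydroxymethyl)-2,3-dihydro-1,4-benzodioxin-6-yl]prop-2-enal, via vinyl dioxolane 9 (not isolated)
Conditions: (1,3-dioxolan-2-ylmethyl)triphenylphosphonium bromide (2.5 equiv), KOtBu, THF, 0 °C to rt; then 1 M HCl, THF, rt
Reagents that add atoms: (1,3-dioxolan-2-ylmethyl)triphenylphosphonium bromide, [Br-].C1COC(C[P+](c2ccccc2)(c2ccccc2)c2ccccc2)O1; water, O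
Why: The same Wittig reaction/acetal hydrolysis as in step 1, with excess ylide covering the free primary alcohol; the dilute acid is too weak to ionise the benzylic aryl ether, so the dioxane stereocenters are untouched.

**Step 5**
Reactants: 10 (E)-3-[(2S,3S)-3-[3,4-bis(benzyloxy)phenyl]-2-(hydroxymethyl)-2,3-dihydro-1,4-benzodioxin-6-yl]prop-2-enal
Product: 12 [(2S,3S)-3-[3,4-bis(benzyloxy)phenyl]-6-[(2R,3R)-3-(hydroxymethyl)oxiran-2-yl]-2,3-dihydro-1,4-benzodioxin-2-yl]methanol, via epoxy aldehyde 11 (not isolated)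
Conditions: (S)-2-{bis[3,5-bis(trifluoromethyl)phenyl](trimethylsilyloxy)methyl}pyrrolidine (10 mol%), 35% aq. H2O2, CH2Cl2, rt; then NaBH4, MeOH, 0 °C; crude product used directly
Reagents that add atoms: hydrogen peroxide, OO
Why: The same Jørgensen-type organocatalytic epoxidation under catalyst control, now with the (S)-catalyst (Re face of C-β shielded, HOO− adds to the Si face) to give the (2S,3R)-epoxy aldehyde and, after reduction, the (2R,3R)-epoxy alcohol; the remote dioxane stereocenters do not interfere, and the minor enantiomer from step 2 ends up as a separable diastereomer.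

**Step 6**
Reactants: 12 [(2S,3S)-3-[3,4-bis(benzyloxy)phenyl]-6-[(2R,3R)-3-(hydroxymethyl)oxiran-2-yl]-2,3-dihydro-1,4-benzodioxin-2-yl]methanol; 6 4-fluoro-3-hydroxybenzaldehyde
Product: 14 (2R,3R)-3-[(2S,3S)-3-[3,4-bis(benzyloxy)phenyl]-2-(hydroxymethyl)-2,3-dihydro-1,4-benzodioxin-6-yl]-2-(hydroxymethyl)-2,3-dihydro-1,4-benzodioxine-6-carbaldehyde, via threo diol ether 13 (not isolated)
Conditions: 6 (1.5 equiv), toluene/CH2Cl2, 40 °C, no base; then Cs2CO3, DMF, 70 °C
Reagents that add atoms: none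
Why: Second use of the syn phenolysis/SNAr annulation of step 3 (the para ring oxygen of dioxane 1 activates this epoxide just as the benzyloxy group did), with retention at both epoxide carbons giving the trans (2R,3R) dioxane 2; the existing benzylic ether of dioxane 1 is not ionised by a phenol or by carbonate.

**Step 7**
Reactants: 14 (2R,3R)-3-[(2S,3S)-3-[3,4-bis(benzyloxy)phenyl]-2-(hydroxymethyl)-2,3-dihydro-1,4-benzodioxin-6-yl]-2-(hydroxymethyl)-2,3-dihydro-1,4-benzodioxine-6-carbaldehyde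
Product: 15 (2R,3R)-3-[(2S,3S)-3-(3,4-dihydroxyphenyl)-2-(hydroxymethyl)-2,3-dihydro-1,4-benzodioxin-6-yl]-2-(hydroxymethyl)-2,3-dihydro-1,4-benzodioxine-6-carbaldehyde
Conditions: H2 (1 atm), 10% Pd/C, EtOAc/THF, rt, stopped at full debenzylation
Reagents that add atoms: none
Why: Hydrogenolysis of aryl benzyl ethers over Pd/C is faster than reduction of the electron-rich aryl aldehyde or cleavage of the cyclic benzylic aryl ethers, and doing it here frees the catechol before any alkene is present.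

**Step 8**
Reactants: 15 (2R,3R)-3-[(2S,3S)-3-(3,4-dihydroxyphenyl)-2-(hydroxymethyl)-2,3-dihydro-1,4-benzodioxin-6-yl]-2-(hydroxymethyl)-2,3-dihydro-1,4-benzodioxine-6-carbaldehyde
Product: 16 methyl (E)-3-[(2R,3R)-3-[(2S,3S)-3-(3,4-dihydroxyphenyl)-2-(hydroxymethyl)-2,3-dihydro-1,4-benzodioxin-6-yl]-2-(hydroxymethyl)-2,3-dihydro-1,4-benzodioxin-6-yl]prop-2-enoate
Conditions: Ph3P=CHCO2Me (2.5 equiv), THF, 60 °C
Reagents that add atoms: methyl (triphenylphosphoranylidene)acetate, COC(=O)C=P(c1ccccc1)(c1ccccc1)c1ccccc1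
Why: Wittig reaction with a stabilised ylide tolerates free phenols and alcohols and gives the E-enoate selectively.

**Step 9**
Reactants: 16 methyl (E)-3-[(2R,3R)-3-[(2S,3S)-3-(3,4-dihydroxyphenyl)-2-(hydroxymethyl)-2,3-dihydro-1,4-benzodioxin-6-yl]-2-(hydroxymethyl)-2,3-dihydro-1,4-benzodioxin-6-yl]prop-2-enoate
Product: 17 (E)-3-[(2R,3R)-3-[(2S,3S)-3-(3,4-dihydroxyphenyl)-2-(hydroxymethyl)-2,3-dihydro-1,4-benzodioxin-6-yl]-2-(hydroxymethyl)-2,3-dihydro-1,4-benzodioxin-6-yl]prop-2-en-1-ol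
Conditions: iBu2AlH (8 equiv), THF, −78 °C to 0 °C; aq. KNaC4H4O6 work-up
Reagents that add atoms: none
Why: 1,2-Reduction of the α,β-unsaturated ester by DIBAL-H (excess to cover the four OH groups) gives the E-allylic alcohol without touching the alkene or any stereocenter.

**Compound list**
1 | 3,4-bis(benzyloxy)benzaldehyde | O=Cc1ccc(OCc2ccccc2)c(OCc2ccccc2)c1 | starting material
2 | 2-{2-[3,4-bis(benzyloxy)phenyl]ethenyl}-1,3-dioxolane (E/Z mixture) | C(=Cc1ccc(OCc2ccccc2)c(OCc2ccccc2)c1)C1OCCO1 | intermediate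
3 | (E)-3-[3,4-bis(benzyloxy)phenyl]prop-2-enal | O=C/C=C/c1ccc(OCc2ccccc2)c(OCc2ccccc2)c1 | intermediate
4 | (2R,3S)-3-[3,4-bis(benzyloxy)phenyl]oxirane-2-carbaldehyde (trans) | O=C[C@@H]1O[C@H]1c1ccc(OCc2ccccc2)c(OCc2ccccc2)c1 | intermediate
5 | [(2S,3S)-3-[3,4-bis(benzyloxy)phenyl]oxiran-2-yl]methanol (trans) | OC[C@@H]1O[C@H]1c1ccc(OCc2ccccc2)c(OCc2ccccc2)c1 | intermediate
6 | 4-fluoro-3-hydroxybenzaldehyde | O=Cc1ccc(F)c(O)c1 | starting material
7 | 3-{[(1S,2S)-1-[3,4-bis(benzyloxy)phenyl]-2,3-dihydroxypropyl]oxy}-4-fluorobenzaldehyde (threo) | O=Cc1ccc(F)c(c1)O[C@@H](c1ccc(OCc2ccccc2)c(OCc2ccccc2)c1)[C@H](CO)O | intermediate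
8 | (2S,3S)-3-[3,4-bis(benzyloxy)phenyl]-2-(hydroxymethyl)-2,3-dihydro-1,4-benzodioxine-6-carbaldehyde (trans) | O=Cc1ccc2c(c1)O[C@@H](c1ccc(OCc3ccccc3)c(OCc3ccccc3)c1)[C@H](CO)O2 | intermediate
9 | [(2S,3S)-3-[3,4-bis(benzyloxy)phenyl]-6-[2-(1,3-dioxolan-2-yl)ethenyl]-2,3-dihydro-1,4-benzodioxin-2-yl]methanol (E/Z mixture) | C(=Cc1ccc2c(c1)O[C@@H](c1ccc(OCc3ccccc3)c(OCc3ccccc3)c1)[C@H](CO)O2)C1OCCO1 | intermediate
10 | (E)-3-[(2S,3S)-3-[3,4-bis(benzyloxy)phenyl]-2-(hydroxymethyl)-2,3-dihydro-1,4-benzodioxin-6-yl]prop-2-enal | O=C/C=C/c1ccc2c(c1)O[C@@H](c1ccc(OCc3ccccc3)c(OCc3ccccc3)c1)[C@H](CO)O2 | intermediate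
11 | (2S,3R)-3-[(2S,3S)-3-[3,4-bis(benzyloxy)phenyl]-2-(hydroxymethyl)-2,3-dihydro-1,4-benzodioxin-6-yl]oxirane-2-carbaldehyde | O=C[C@H]1O[C@@H]1c1ccc2c(c1)O[C@@H](c1ccc(OCc3ccccc3)c(OCc3ccccc3)c1)[C@H](CO)O2 | intermediate
12 | [(2S,3S)-3-[3,4-bis(benzyloxy)phenyl]-6-[(2R,3R)-3-(hydroxymethyl)oxiran-2-yl]-2,3-dihydro-1,4-benzodioxin-2-yl]methanol | OC[C@H]1O[C@@H]1c1ccc2c(c1)O[C@@H](c1ccc(OCc3ccccc3)c(OCc3ccccc3)c1)[C@H](CO)O2 | intermediate
13 | 3-{[(1R,2R)-1-[(2S,3S)-3-[3,4-bis(benzyloxy)phenyl]-2-(hydroxymethyl)-2,3-dihydro-1,4-benzodioxin-6-yl]-2,3-dihydroxypropyl]oxy}-4-fluorobenzaldehyde (threo) | O=Cc1ccc(F)c(c1)O[C@H](c1ccc2c(c1)O[C@@H](c1ccc(OCc3ccccc3)c(OCc3ccccc3)c1)[C@H](CO)O2)[C@@H](CO)O | intermediate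
14 | (2R,3R)-3-[(2S,3S)-3-[3,4-bis(benzyloxy)phenyl]-2-(hydroxymethyl)-2,3-dihydro-1,4-benzodioxin-6-yl]-2-(hydroxymethyl)-2,3-dihydro-1,4-benzodioxine-6-carbaldehyde | O=Cc1ccc2c(c1)O[C@H](c1ccc3c(c1)O[C@@H](c1ccc(OCc4ccccc4)c(OCc4ccccc4)c1)[C@H](CO)O3)[C@@H](CO)O2 | intermediate
15 | (2R,3R)-3-[(2S,3S)-3-(3,4-dihydroxyphenyl)-2-(hydroxymethyl)-2,3-dihydro-1,4-benzodioxin-6-yl]-2-(hydroxymethyl)-2,3-dihydro-1,4-benzodioxine-6-carbaldehyde | O=Cc1ccc2c(c1)O[C@H](c1ccc3c(c1)O[C@@H](c1ccc(O)c(O)c1)[C@H](CO)O3)[C@@H](CO)O2 | intermediate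
16 | methyl (E)-3-[(2R,3R)-3-[(2S,3S)-3-(3,4-dihydroxyphenyl)-2-(hydroxymethyl)-2,3-dihydro-1,4-benzodioxin-6-yl]-2-(hydroxymethyl)-2,3-dihydro-1,4-benzodioxin-6-yl]prop-2-enoate | COC(=O)/C=C/c1ccc2c(c1)O[C@H](c1ccc3c(c1)O[C@@H](c1ccc(O)c(O)c1)[C@H](CO)O3)[C@@H](CO)O2 | intermediate
17 | (E)-3-[(2R,3R)-3-[(2S,3S)-3-(3,4-dihydroxyphenyl)-2-(hydroxymethyl)-2,3-dihydro-1,4-benzodioxin-6-yl]-2-(hydroxymethyl)-2,3-dihydro-1,4-benzodioxin-6-yl]prop-2-en-1-ol (CNP0234042.2) | OC/C=C/c1ccc2c(c1)O[C@H](c1ccc3c(c1)O[C@@H](c1ccc(O)c(O)c1)[C@H](CO)O3)[C@@H](CO)O2 | target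

**Step count**
Total steps: 9. Longest linear sequence: 9 steps (from 1).

**Three steps most likely to fail**

Step 3 (the proposed new annulation; the method recurs in step 6). The risks are partial inversion at the benzylic carbon (giving cis dioxane), Meinwald rearrangement of the electron-rich epoxide, and seven-membered closure through the primary alkoxide. The fallback uses known chemistry and thermodynamic instead of kinetic control. It sets out from 5 and 6: Cs2CO3 in DMF at 50 °C lets the phenoxide of 6 open the epoxide by SN2 with inversion at the benzylic carbon to give 3-{[(1R,2S)-1-[3,4-bis(benzyloxy)phenyl]-2,3-dihydroxypropyl]oxy}-4-fluorobenzaldehyde F2. Warming to 80 °C closes it by SNAr to the cis dioxane (2S,3R)-3-[3,4-bis(benzyloxy)phenyl]-2-(hydroxymethyl)-2,3-dihydro-1,4-benzodioxine-6-carbaldehyde F3. BF3·OEt2 in CH2Cl2 at 0 °C then epimerises the benzylic C3 through the p-benzyloxybenzyl cation to the more stable trans isomer, coming back to the route at 8. C2, which carries the absolute configuration, is never ionised.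

Step 2. The 3,4-dioxygenated enal is a sluggish iminium acceptor, and the p-alkoxyaryl epoxide is acid-labile (hydrolysis, rearrangement). The fallback replaces nucleophilic iminium epoxidation by electrophilic dioxirane epoxidation. It sets out from 3: NaBH4 with CeCl3·7H2O in MeOH at 0 °C gives (E)-3-[3,4-bis(benzyloxy)phenyl]prop-2-en-1-ol F1. Shi epoxidation of F1 with the L-fructose-derived ketone 1,2:4,5-di-O-isopropylidene-β-L-erythro-2,3-hexodiulo-2,6-pyranose (30 mol%), KHSO5 (as 2KHSO5·KHSO4·K2SO4), K2CO3 and Bu4NHSO4 in MeCN/dimethoxymethane/aqueous buffer at pH about 10.5 and 0 °C comes back to the route at 5. The basic buffer protects the labile epoxide throughout.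

Step 7. Hydrogenolysis may over-reduce the aryl aldehyde or open a benzylic C–O bond of a dioxane. The fallback changes the order and removes the benzyl groups without hydrogen. It sets out from 14: the Wittig reaction is run first (Ph3P=CHCO2Me, toluene, 80 °C) to give methyl (E)-3-[(2R,3R)-3-[(2S,3S)-3-[3,4-bis(benzyloxy)phenyl]-2-(hydroxymethyl)-2,3-dihydro-1,4-benzodioxin-6-yl]-2-(hydroxymethyl)-2,3-dihydro-1,4-benzodioxin-6-yl]prop-2-enoate F4. Its benzyl ethers are then cleaved by BCl3 with pentamethylbenzene as cation scavenger in CH2Cl2 at −78 °C, which leaves the alkene and the ester alone, coming back to the route at 16.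

**Further compounds**
F1 | step 2 | (E)-3-[3,4-bis(benzyloxy)phenyl]prop-2-en-1-ol | OC/C=C/c1ccc(OCc2ccccc2)c(OCc2ccccc2)c1
F2 | step 3 | 3-{[(1R,2S)-1-[3,4-bis(benzyloxy)phenyl]-2,3-dihydroxypropyl]oxy}-4-fluorobenzaldehyde | O=Cc1ccc(F)c(c1)O[C@H](c1ccc(OCc2ccccc2)c(OCc2ccccc2)c1)[C@H](CO)O
F3 | step 3 | (2S,3R)-3-[3,4-bis(benzyloxy)phenyl]-2-(hydroxymethyl)-2,3-dihydro-1,4-benzodioxine-6-carbaldehyde | O=Cc1ccc2c(c1)O[C@H](c1ccc(OCc3ccccc3)c(OCc3ccccc3)c1)[C@H](CO)O2
F4 | step 7 | methyl (E)-3-[(2R,3R)-3-[(2S,3S)-3-[3,4-bis(benzyloxy)phenyl]-2-(hydroxymethyl)-2,3-dihydro-1,4-benzodioxin-6-yl]-2-(hydroxymethyl)-2,3-dihydro-1,4-benzodioxin-6-yl]prop-2-enoate | COC(=O)/C=C/c1ccc2c(c1)O[C@H](c1ccc3c(c1)O[C@@H](c1ccc(OCc4ccccc4)c(OCc4ccccc4)c1)[C@H](CO)O3)[C@@H](CO)O2
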